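**Plan**

1. The target is epioritin-(4β→6)-epioritin-4β-ol (epioritin = (2R,3R)-2,3-cis-3',4',7,8-tetrahydroxyflavan-3-ol; flavan numbering). The retrosynthesis cuts the eight phenolic O–H bonds (benzyl ethers), the C4–OH of the lower unit (carried as a C4–S aryl sulfide), the interflavan C4–C6 bond and, inside ring C of the upper unit, the C4–C4a bond, with C3 rejoined to C4a.
2. That last cut turns ring C (O1, C2, C3, C4, C4a, C8a) into the five-membered ring O1–C2–C3–C4a–C8a of a cis-2-aryl-2,3-dihydrobenzofuran whose C3 carries C4 outside the ring as a gem-diacyloxymethyl group.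
3. The feature that permits this is ring A: C4a has O1 ortho and the 7-oxygen para, so it can bridge C3 and C4 as a phenonium ion. The acyloxy group left on C4 then captures C3, and the resulting C3/C4 dioxolanylium ion opens at the benzylic C4.
4. Forward: ether union of the ring A aldehyde with the ring B benzyl chloride, homologation to an aryldiazoacetate, and rhodium-catalysed C–H insertion to close the dihydrofuran (C2–C3). The derived aldehyde is converted into two acylals: the dipropanoate is ring-enlarged with a thiol (lower unit), and the diacetate is ring-enlarged with C6 of that lower unit (upper ring C and interflavan bond together). Deacylation, C–S to C–OH exchange and hydrogenolysis finish the route.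
5. Stereochemistry: C2 and the cis C2/C3 relation of both units come from the chiral dirhodium catalyst. Each C3–O is set by inversion when the acyloxy group displaces ring A. Each C4 is set by attack anti to the dioxolanylium bridge and, for the final C4–OH, anti to the 3-OH.

Key step: step 10

Assumption: Rh2(R-PTTL)4 is taken to induce the (2S,3R) sense on this substrate; if the induction proves opposite, the enantiomeric catalyst Rh2(S-PTTL)4 is used and nothing else changes.

**Route**

Step 1
Reactants: 1 2,3,4-trihydroxybenzaldehyde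
Product: 2 3,4-bis(benzyloxy)-2-hydroxybenzaldehyde
Conditions: BnBr (2.1 equiv), K2CO3 (2.2 equiv), DMF, 0 °C → rt
Reagents that add atoms: benzyl bromide, BrCc1ccccc1
Why: Williamson etherification: the 2-OH is held in a hydrogen bond to the aldehyde and gives the least nucleophilic phenoxide, so two equivalents of benzyl bromide should alkylate only O4 and O3; no stereocentre is formed.

Step 2
Reactants: 2 3,4-bis(benzyloxy)-2-hydroxybenzaldehyde; 3 3,4-bis(benzyloxy)benzyl chloride
Product: 4 3,4-bis(benzyloxy)-2-{[3,4-bis(benzyloxy)phenyl]methoxy}benzaldehyde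
Conditions: K2CO3, NaI (cat.), DMF, 60 °C
Reagents that add atoms: none
Why: Williamson etherification of the remaining chelated phenol with the benzylic chloride (activated in situ as the iodide by Finkelstein exchange) joins rings A and B through the future O1–C2 bond; no stereocentre is formed.

Step 3
Reactants: 4 3,4-bis(benzyloxy)-2-{[3,4-bis(benzyloxy)phenyl]methoxy}benzaldehyde
Product: 5 ethyl (Z)-2-(3,4-bis(benzyloxy)-2-{[3,4-bis(benzyloxy)phenyl]methoxy}phenyl)-3-hydroxyprop-2-enoate
Conditions: N2CHCO2Et (1.3 equiv), [(η5-C5H5)Fe(CO)2(THF)]BF4 (10 mol %), CH2Cl2, 0 °C → rt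
Reagents that add atoms: ethyl diazoacetate, CCOC(=O)C=[N+]=[N-]
Why: Lewis-acid-catalysed aldehyde–diazoacetate homologation: the diazo carbon adds to the iron-bound aldehyde and the electron-rich aryl group shifts to it with loss of N2 (1,2-aryl shift, favoured over hydride shift for alkoxy-substituted benzaldehydes), which should give the formyl arylacetate as its hydrogen-bonded Z-enol; no stereocentre is formed.

Step 4
Reactants: 5 ethyl (Z)-2-(3,4-bis(benzyloxy)-2-{[3,4-bis(benzyloxy)phenyl]methoxy}phenyl)-3-hydroxyprop-2-enoate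
Product: 6 ethyl 2-(3,4-bis(benzyloxy)-2-{[3,4-bis(benzyloxy)phenyl]methoxy}phenyl)-2-diazoacetate
Conditions: 4-AcNHC6H4SO2N3 (1.2 equiv), Et3N, MeCN, 0 °C → rt
Reagents that add atoms: 4-acetamidobenzenesulfonyl azide, CC(=O)Nc1ccc(cc1)S(=O)(=O)N=[N+]=[N-]
Why: Regitz deformylative diazo transfer: the enolate attacks the terminal nitrogen of the sulfonyl azide and the triazoline fragments with loss of the formyl group as an N-formylsulfonamide, leaving the donor/acceptor diazo ester; no stereocentre is formed.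

Step 5
Reactants: 6 ethyl 2-(3,4-bis(benzyloxy)-2-{[3,4-bis(benzyloxy)phenyl]methoxy}phenyl)-2-diazoacetate
Product: 7 ethyl (2S,3R)-6,7-bis(benzyloxy)-2-[3,4-bis(benzyloxy)phenyl]-2,3-dihydro-1-benzofuran-3-carboxylate (2,3-cis)
Conditions: Rh2(R-PTTL)4 [dirhodium tetrakis(N-phthaloyl-(R)-tert-leucinate)] (1 mol %), toluene, −60 °C
Reagents that add atoms: none
Why: Intramolecular 1,5 C–H insertion of the dirhodium carbenoid into the benzylic ether C–H bond (activated by oxygen and by the dialkoxyphenyl ring) closes the dihydrofuran through the C2–C3 bond in one concerted event, so the chiral phthaloyl-tert-leucinate ligands set C2 and C3 together and the kinetic cis isomer should result.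

Step 6
Reactants: 7 ethyl (2S,3R)-6,7-bis(benzyloxy)-2-[3,4-bis(benzyloxy)phenyl]-2,3-dihydro-1-benzofuran-3-carboxylate (2,3-cis)
Product: 8 (2S,3R)-6,7-bis(benzyloxy)-2-[3,4-bis(benzyloxy)phenyl]-2,3-dihydro-1-benzofuran-3-carbaldehyde (2,3-cis)
Conditions: i-Bu2AlH (1.1 equiv), CH2Cl2, −78 °C; MeOH then aq. KNaC4H4O6, 0 °C; crude product divided into two portions and used at once in steps 7 and 9
Reagents that add atoms: none
Why: Partial reduction of the ester by i-Bu2AlH: the aluminium hemiacetal is stable at −78 °C and releases the aldehyde only on cold neutral work-up, which should keep the enolisable cis C3 centre intact; no new stereocentre is formed.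

Step 7
Reactants: 8 (2S,3R)-6,7-bis(benzyloxy)-2-[3,4-bis(benzyloxy)phenyl]-2,3-dihydro-1-benzofuran-3-carbaldehyde (2,3-cis)
Product: 9 [(2S,3R)-6,7-bis(benzyloxy)-2-[3,4-bis(benzyloxy)phenyl]-2,3-dihydro-1-benzofuran-3-yl]methanediyl dipropanoate (2,3-cis)
Conditions: (EtCO)2O (3 equiv), LiBF4 (10 mol %), CH2Cl2, 0 °C → rt
Reagents that add atoms: propanoic anhydride, CCC(=O)OC(=O)CC
Why: Lewis-acid-catalysed acylal formation (addition of the anhydride across the aldehyde C=O) under mild conditions turns the enolisable aldehyde into a configurationally fixed gem-dipropanoate, the latent C4 of the lower flavan unit with its two leaving groups; propanoate is used here and acetate in step 9 so that the two units carry different 3-O-acyl labels and cross-coupling in step 10 can be told from self-condensation of either series; no stereocentre is changed.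

Step 8
Reactants: 9 [(2S,3R)-6,7-bis(benzyloxy)-2-[3,4-bis(benzyloxy)phenyl]-2,3-dihydro-1-benzofuran-3-yl]methanediyl dipropanoate (2,3-cis)
Product: 11 (2R,3S,4S)-7,8-bis(benzyloxy)-2-[3,4-bis(benzyloxy)phenyl]-4-[(2,6-dimethylphenyl)sulfanyl]-3,4-dihydro-2H-chromen-3-yl propanoate (2,3-cis-3,4-trans), via 2-ethyl-1,3-dioxolan-2-ylium ion 10 (not isolated)
Conditions: 2,6-Me2C6H3SH (1.5 equiv), BF3·OEt2 (0.3 equiv), 4 Å molecular sieves, CH2Cl2, −78 → −40 °C
Reagents that add atoms: 2,6-dimethylbenzenethiol, Cc1cccc(C)c1S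
Why: Proposed new method: BF3 should ionise one propanoate of the gem-dipropanoate with Ar1-3 participation of the electron-rich ring A (phenonium ion), and the second propanoate then displaces the bridging aryl carbon from C3 with inversion, so that ring A has moved from C3 to the exocyclic carbon (a Wagner–Meerwein ring enlargement, the reverse of the known oxidative ring contraction of flavanones to 2-aryl-2,3-dihydrobenzofuran-3-carboxylates and close to the phenonium ring enlargement of benzocycloalkylmethyl sulfonates) and the cis precursor gives the 2,3-cis dioxolanylium ion 10, which the thiol opens at the benzylic C4 anti to the bridge (3,4-trans) as in the established Lewis-acid thiolysis of 3-acyloxy-4-oxyflavans.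

Step 9
Reactants: 8 (2S,3R)-6,7-bis(benzyloxy)-2-[3,4-bis(benzyloxy)phenyl]-2,3-dihydro-1-benzofuran-3-carbaldehyde (2,3-cis)
Product: 12 [(2S,3R)-6,7-bis(benzyloxy)-2-[3,4-bis(benzyloxy)phenyl]-2,3-dihydro-1-benzofuran-3-yl]methanediyl diacetate (2,3-cis)
Conditions: Ac2O (3 equiv), LiBF4 (10 mol %), CH2Cl2, 0 °C → rt
Reagents that add atoms: acetic anhydride, CC(=O)OC(C)=O
Why: Lewis-acid-catalysed acylal formation (addition of acetic anhydride across the aldehyde C=O) turns the second portion of the enolisable aldehyde into the configurationally fixed gem-diacetate, the latent C4 of the upper flavan unit with its two leaving groups; no stereocentre is changed.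

Step 10
Reactants: 12 [(2S,3R)-6,7-bis(benzyloxy)-2-[3,4-bis(benzyloxy)phenyl]-2,3-dihydro-1-benzofuran-3-yl]methanediyl diacetate (2,3-cis); 11 (2R,3S,4S)-7,8-bis(benzyloxy)-2-[3,4-bis(benzyloxy)phenyl]-4-[(2,6-dimethylphenyl)sulfanyl]-3,4-dihydro-2H-chromen-3-yl propanoate (2,3-cis-3,4-trans)
Product: 14 3-O-acetyl-7,8,3',4'-tetra-O-benzylepioritin-(4β→6)-7,8,3',4'-tetra-O-benzyl-4β-[(2,6-dimethylphenyl)sulfanyl]-3-O-propanoylepioritin, via acetoxonium ion 13 (not isolated)
Conditions: 11 (3.0 equiv), BF3·OEt2 (0.5 equiv), 4 Å molecular sieves, CH2Cl2, −78 → −30 °C, 12 added over 2 h; excess 11 recovered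
Reagents that add atoms: none
Why: Proposed new method: BF3 should ionise one acetate of 12 with Ar1-3 participation of ring A, whose ipso carbon C4a (ortho to O1, para to the 7-benzyloxy group) bridges to the acetal carbon as a phenonium ion; the second acetate then displaces C4a from C3 through its carbonyl oxygen, so that ring A has moved from C3 to the former exocyclic carbon, the dihydrofuran has become ring C of the flavan and the charge rests in the 3,4-fused acetoxonium ion 13, which C6 of 11 opens at the benzylic C4. The closest known reactions are the phenonium ring enlargement of benzocycloalkylmethyl sulfonates and, across this very bond but in the opposite direction, the oxidative ring contraction of flavanones and 2H-chromenes by PhI(OAc)2 or Tl(NO3)3 to 2-aryl-2,3-dihydrobenzofuran-3-carboxylates and acetals; the direction is reversed here because an acyloxy group makes the exocyclic cation the least stable and the dioxolan-2-ylium ion the most stable species on the path. Ring C is closed by ring enlargement (C4–C4a formed by ipso attack in a 3-exo sense, C3–C4a broken) and not by cyclisation of a chain, and the dioxolanylium ring closes by 5-exo attack of the acetate carbonyl oxygen on C3. C2 is not touched; C3 is set by inversion as the acetate enters anti to the departing aryl carbon, which translates the cis relation of 12 into the 2,3-cis flavan; C4 is set when the arene attacks anti to the acetoxonium bridge (3,4-trans, 4β). The step needs aryl migration to win over hydride and C2 migration, which the two oxygen donors on ring A and the in-plane, non-conjugating position of the C2–C3 bond secure; it needs C6 of 11 (para to O1, ortho to 7-OBn, remote from the C4 sulfide) to react rather than C5 or ring B; it needs 11 to outrun ring A of unreacted 12, which slow addition of 12 to excess 11 secures; and it needs the C4–S bond of 11 to survive, which the hard Lewis acid BF3 secures.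

Step 11
Reactants: 14 3-O-acetyl-7,8,3',4'-tetra-O-benzylepioritin-(4β→6)-7,8,3',4'-tetra-O-benzyl-4β-[(2,6-dimethylphenyl)sulfanyl]-3-O-propanoylepioritin
Product: 15 7,8,3',4'-tetra-O-benzylepioritin-(4β→6)-7,8,3',4'-tetra-O-benzyl-4β-[(2,6-dimethylphenyl)sulfanyl]epioritin
Conditions: K2CO3 (0.3 equiv), MeOH–THF 1:1, rt
Reagents that add atoms: none
Why: Base-catalysed transesterification (methanolysis) removes the secondary acetate and the secondary propanoate while the aryl benzyl ethers and the thioether are inert to carbonate; no stereocentre is touched.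

Step 12
Reactants: 15 7,8,3',4'-tetra-O-benzylepioritin-(4β→6)-7,8,3',4'-tetra-O-benzyl-4β-[(2,6-dimethylphenyl)sulfanyl]epioritin
Product: 16 7,8,3',4'-tetra-O-benzylepioritin-(4β→6)-7,8,3',4'-tetra-O-benzylepioritin-4β-ol
Conditions: AgBF4 (1.5 equiv), 2,6-di-tert-butyl-4-methylpyridine (2 equiv), THF–H2O 10:1, 0 °C, dark
Reagents that add atoms: water, O
Why: Silver-assisted SN1 hydrolysis of the benzylic thioether: the thiophilic silver ion pulls the arylthiolate off C4 of the lower unit and water adds to the 7-alkoxy-stabilised cation from the face anti to the axial 3-OH of the 2,3-cis ring, which should give the 3,4-trans (4β) alcohol, while the hindered pyridine base keeps the medium neutral.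

Step 13
Reactants: 16 7,8,3',4'-tetra-O-benzylepioritin-(4β→6)-7,8,3',4'-tetra-O-benzylepioritin-4β-ol
Product: 17 CNP0143773.2 epioritin-(4β→6)-epioritin-4β-ol
Conditions: H2 (1 atm), Pd(OH)2/C, THF–MeOH 1:1, rt, short contact time
Reagents that add atoms: none
Why: Hydrogenolysis of the eight aryl benzyl ethers over Pd(OH)2 on carbon in neutral solvent, where aryl O–benzyl bonds should cleave much faster than the benzylic C4–OH or the interflavan C–C bond; no stereocentre is touched.

**Compound list**

1 | 2,3,4-trihydroxybenzaldehyde | O=Cc1ccc(O)c(O)c1O | starting material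
2 | 3,4-bis(benzyloxy)-2-hydroxybenzaldehyde | O=Cc1ccc(OCc2ccccc2)c(OCc2ccccc2)c1O | intermediate
3 | 3,4-bis(benzyloxy)benzyl chloride | ClCc1ccc(OCc2ccccc2)c(OCc2ccccc2)c1 | starting material
4 | 3,4-bis(benzyloxy)-2-{[3,4-bis(benzyloxy)phenyl]methoxy}benzaldehyde | O=Cc1ccc(OCc2ccccc2)c(OCc2ccccc2)c1OCc1ccc(OCc2ccccc2)c(OCc2ccccc2)c1 | intermediate
5 | ethyl (Z)-2-(3,4-bis(benzyloxy)-2-{[3,4-bis(benzyloxy)phenyl]methoxy}phenyl)-3-hydroxyprop-2-enoate | O/C=C(C(=O)OCC)/c1ccc(OCc2ccccc2)c(OCc2ccccc2)c1OCc1ccc(OCc2ccccc2)c(OCc2ccccc2)c1 | intermediate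
6 | ethyl 2-(3,4-bis(benzyloxy)-2-{[3,4-bis(benzyloxy)phenyl]methoxy}phenyl)-2-diazoacetate | CCOC(=O)C(=[N+]=[N-])c1ccc(OCc2ccccc2)c(OCc2ccccc2)c1OCc1ccc(OCc2ccccc2)c(OCc2ccccc2)c1 | intermediate
7 | ethyl (2S,3R)-6,7-bis(benzyloxy)-2-[3,4-bis(benzyloxy)phenyl]-2,3-dihydro-1-benzofuran-3-carboxylate (2,3-cis) | c1ccccc1COc1ccc(cc1OCc1ccccc1)[C@H]2Oc3c(ccc(OCc4ccccc4)c3OCc3ccccc3)[C@H]2C(=O)OCC | intermediate
8 | (2S,3R)-6,7-bis(benzyloxy)-2-[3,4-bis(benzyloxy)phenyl]-2,3-dihydro-1-benzofuran-3-carbaldehyde (2,3-cis) | c1ccccc1COc1ccc(cc1OCc1ccccc1)[C@H]2Oc3c(ccc(OCc4ccccc4)c3OCc3ccccc3)[C@H]2C=O | intermediate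
9 | [(2S,3R)-6,7-bis(benzyloxy)-2-[3,4-bis(benzyloxy)phenyl]-2,3-dihydro-1-benzofuran-3-yl]methanediyl dipropanoate (2,3-cis) | c1ccccc1COc1ccc(cc1OCc1ccccc1)[C@H]2Oc3c(ccc(OCc4ccccc4)c3OCc3ccccc3)[C@H]2C(OC(=O)CC)OC(=O)CC | intermediate
10 | 2-ethyl-1,3-dioxolan-2-ylium ion cis-fused across O–C3 and O–C4 of (2R)-7,8,3',4'-tetrakis(benzyloxy)flavan, bridge cis to the 2-aryl group, propanoyloxytrifluoroborate salt | c1ccccc1COc1ccc(cc1OCc1ccccc1)[C@H]2Oc3c(ccc(OCc4ccccc4)c3OCc3ccccc3)[C@H]3[O+]=C(CC)O[C@@H]23.CCC(=O)O[B-](F)(F)F | intermediate (not isolated)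
11 | (2R,3S,4S)-7,8-bis(benzyloxy)-2-[3,4-bis(benzyloxy)phenyl]-4-[(2,6-dimethylphenyl)sulfanyl]-3,4-dihydro-2H-chromen-3-yl propanoate (2,3-cis-3,4-trans; 7,8,3',4'-tetra-O-benzyl-3-O-propanoylepioritin 4β-sulfide) | c1ccccc1COc1ccc(cc1OCc1ccccc1)[C@H]2Oc3c(ccc(OCc4ccccc4)c3OCc3ccccc3)[C@H](Sc3c(C)cccc3C)[C@H]2OC(=O)CC | intermediate
12 | [(2S,3R)-6,7-bis(benzyloxy)-2-[3,4-bis(benzyloxy)phenyl]-2,3-dihydro-1-benzofuran-3-yl]methanediyl diacetate (2,3-cis) | c1ccccc1COc1ccc(cc1OCc1ccccc1)[C@H]2Oc3c(ccc(OCc4ccccc4)c3OCc3ccccc3)[C@H]2C(OC(C)=O)OC(C)=O | intermediate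
13 | acetoxonium ion: 2-methyl-1,3-dioxolan-2-ylium ion cis-fused across O–C3 and O–C4 of (2R)-7,8,3',4'-tetrakis(benzyloxy)flavan, bridge cis to the 2-aryl group, acetoxytrifluoroborate salt | c1ccccc1COc1ccc(cc1OCc1ccccc1)[C@H]2Oc3c(ccc(OCc4ccccc4)c3OCc3ccccc3)[C@H]3[O+]=C(C)O[C@@H]23.CC(=O)O[B-](F)(F)F | intermediate (not isolated)
14 | 3-O-acetyl-7,8,3',4'-tetra-O-benzylepioritin-(4β→6)-7,8,3',4'-tetra-O-benzyl-4β-[(2,6-dimethylphenyl)sulfanyl]-3-O-propanoylepioritin (both units 2R, 2,3-cis-3,4-trans) | c1ccccc1COc1ccc(cc1OCc1ccccc1)[C@H]2Oc3c(ccc(OCc4ccccc4)c3OCc3ccccc3)[C@H](c3cc4c(c(OCc5ccccc5)c3OCc3ccccc3)O[C@H](c3ccc(OCc5ccccc5)c(OCc5ccccc5)c3)[C@H](OC(=O)CC)[C@H]4Sc3c(C)cccc3C)[C@H]2OC(C)=O | intermediate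
15 | 7,8,3',4'-tetra-O-benzylepioritin-(4β→6)-7,8,3',4'-tetra-O-benzyl-4β-[(2,6-dimethylphenyl)sulfanyl]epioritin | c1ccccc1COc1ccc(cc1OCc1ccccc1)[C@H]2Oc3c(ccc(OCc4ccccc4)c3OCc3ccccc3)[C@H](c3cc4c(c(OCc5ccccc5)c3OCc3ccccc3)O[C@H](c3ccc(OCc5ccccc5)c(OCc5ccccc5)c3)[C@H](O)[C@H]4Sc3c(C)cccc3C)[C@H]2O | intermediate
16 | 7,8,3',4'-tetra-O-benzylepioritin-(4β→6)-7,8,3',4'-tetra-O-benzylepioritin-4β-ol | c1ccccc1COc1ccc(cc1OCc1ccccc1)[C@H]2Oc3c(ccc(OCc4ccccc4)c3OCc3ccccc3)[C@H](c3cc4c(c(OCc5ccccc5)c3OCc3ccccc3)O[C@H](c3ccc(OCc5ccccc5)c(OCc5ccccc5)c3)[C@H](O)[C@H]4O)[C@H]2O | intermediate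
17 | CNP0143773.2, epioritin-(4β→6)-epioritin-4β-ol; (2R,3R,4S)-2-(3,4-dihydroxyphenyl)-4-[(2R,3R,4S)-2-(3,4-dihydroxyphenyl)-3,4,7,8-tetrahydroxy-3,4-dihydro-2H-chromen-6-yl]-3,4-dihydro-2H-chromene-3,7,8-triol | Oc1ccc([C@H]2Oc3c(ccc(O)c3O)[C@H](c3cc4c(c(O)c3O)O[C@H](c3ccc(O)c(O)c3)[C@H](O)[C@H]4O)[C@H]2O)cc1O | target

**Step count**

Total step count: 13. Longest linear sequence: 12 steps (steps 1–6 to aldehyde 8, then steps 7, 8, 10, 11, 12 and 13). Step 9 is the only step off that line, and 3 is the only other purchased building block.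

**Steps most likely to fail**

1. Step 8 (proposed new method). The thiol may attack the acetal carbon before ring A has migrated (O,S-acetal formation). A hydride shift from C3 may outrun aryl bridging and lead to aromatisation to the benzofuran. Enolisation at the aldehyde stage may already have eroded the cis relation, so that the 2,3-trans flavan forms.
Fallback (known chemistry, no aldehyde): it sets out from 7. LiAlH4 in THF at 0 °C should give the cis alcohol [(2S,3S)-6,7-bis(benzyloxy)-2-[3,4-bis(benzyloxy)phenyl]-2,3-dihydro-1-benzofuran-3-yl]methanol F1. TsCl in pyridine converts it into its 4-methylbenzenesulfonate F2. Buffered solvolysis in propanoic acid (EtCO2H, EtCO2Na, 70 °C), the classical phenonium ring enlargement of a β-arylalkyl sulfonate with double inversion, should give (2R,3R)-7,8,3',4'-tetra-O-benzyl-3-O-propanoylepioritin F3. Benzylic oxidation at C4 with DDQ and MeOH in CH2Cl2 at rt gives 7,8,3',4'-tetra-O-benzyl-4β-methoxy-3-O-propanoylepioritin F4. Thiolysis with 2,6-dimethylbenzenethiol and BF3·OEt2 (CH2Cl2, −78 → 0 °C), with neighbouring-group control by the 3-propanoate, comes back to the route at 11.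

2. Step 10 (proposed new method, key step). The acetoxonium ion may be consumed by ring A of unreacted 12 or of product 14 (oligomer formation), or it may lose a proton faster than the weakly nucleophilic arene of 11 adds. Attack at the acetal carbon before migration is also conceivable.
Fallback (known chemistry): ring enlargement and bond formation are separated. It sets out from 7, which is taken by way of the alcohol F1 to the 4-methylbenzenesulfonate F2 as described for step 8. Buffered acetolysis (AcOH, NaOAc, 70 °C) should give (2R,3R)-3-O-acetyl-7,8,3',4'-tetra-O-benzylepioritin F5. DDQ and MeOH in CH2Cl2 at rt give 3-O-acetyl-7,8,3',4'-tetra-O-benzyl-4β-methoxyepioritin F6. F6 (1 equiv) is then condensed with 11 (3 equiv) by BF3·OEt2 in CH2Cl2 at −78 → −30 °C, the established 4-alkoxyflavan/flavan coupling with neighbouring-group control by the 3-acetate. This comes back to the route at 14.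

3. Step 13. The activated benzylic C4–OH bond may be hydrogenolysed alongside the benzyl ethers (over-reduction to the 4-deoxy dimer).
Fallback: the order is inverted and hydrogen is avoided. It sets out from 15. BCl3 with pentamethylbenzene in CH2Cl2 at −78 °C removes the eight benzyl groups in the presence of the sulfide and should give epioritin-(4β→6)-4β-[(2,6-dimethylphenyl)sulfanyl]epioritin F7. Silver-assisted hydrolysis (AgBF4, aqueous acetone, 0 °C, under argon) then exchanges sulfur for hydroxyl as the last operation and comes back to the route at 17.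

Further compounds
F1 | step 8 | [(2S,3S)-6,7-bis(benzyloxy)-2-[3,4-bis(benzyloxy)phenyl]-2,3-dihydro-1-benzofuran-3-yl]methanol (2,3-cis) | c1ccccc1COc1ccc(cc1OCc1ccccc1)[C@H]2Oc3c(ccc(OCc4ccccc4)c3OCc3ccccc3)[C@H]2CO
F2 | step 8 | [(2S,3S)-6,7-bis(benzyloxy)-2-[3,4-bis(benzyloxy)phenyl]-2,3-dihydro-1-benzofuran-3-yl]methyl 4-methylbenzenesulfonate (2,3-cis) | c1ccccc1COc1ccc(cc1OCc1ccccc1)[C@H]2Oc3c(ccc(OCc4ccccc4)c3OCc3ccccc3)[C@H]2COS(=O)(=O)c5ccc(C)cc5
F3 | step 8 | (2R,3R)-7,8-bis(benzyloxy)-2-[3,4-bis(benzyloxy)phenyl]-3,4-dihydro-2H-chromen-3-yl propanoate (7,8,3',4'-tetra-O-benzyl-3-O-propanoylepioritin) | c1ccccc1COc1ccc(cc1OCc1ccccc1)[C@H]2Oc3c(ccc(OCc4ccccc4)c3OCc3ccccc3)C[C@H]2OC(=O)CC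
F4 | step 8 | 7,8,3',4'-tetra-O-benzyl-4β-methoxy-3-O-propanoylepioritin (2R, 2,3-cis-3,4-trans) | c1ccccc1COc1ccc(cc1OCc1ccccc1)[C@H]2Oc3c(ccc(OCc4ccccc4)c3OCc3ccccc3)[C@H](OC)[C@H]2OC(=O)CC
F5 | step 10 | (2R,3R)-7,8-bis(benzyloxy)-2-[3,4-bis(benzyloxy)phenyl]-3,4-dihydro-2H-chromen-3-yl acetate (3-O-acetyl-7,8,3',4'-tetra-O-benzylepioritin) | c1ccccc1COc1ccc(cc1OCc1ccccc1)[C@H]2Oc3c(ccc(OCc4ccccc4)c3OCc3ccccc3)C[C@H]2OC(C)=O
F6 | step 10 | 3-O-acetyl-7,8,3',4'-tetra-O-benzyl-4β-methoxyepioritin (2R, 2,3-cis-3,4-trans) | c1ccccc1COc1ccc(cc1OCc1ccccc1)[C@H]2Oc3c(ccc(OCc4ccccc4)c3OCc3ccccc3)[C@H](OC)[C@H]2OC(C)=O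
F7 | step 13 | epioritin-(4β→6)-4β-[(2,6-dimethylphenyl)sulfanyl]epioritin | Oc1ccc([C@H]2Oc3c(ccc(O)c3O)[C@H](c3cc4c(c(O)c3O)O[C@H](c3ccc(O)c(O)c3)[C@H](O)[C@H]4Sc3c(C)cccc3C)[C@H]2O)cc1O
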